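## Retrosynthetic overview

- **Feature:** C2 and C3 of pyranone ring B are the former C2=C3 double bond of a 2-methylchromone. The tertiary carbinol carbon C4' lies four carbons out from C2, so its oxygen can be tied as an ester to a disposable carboxyl group on C3.
- **Late disconnections:** first the phenol pivalate. Then the C3–CO2 bond and the C4'–O acyl bond, which lead back to an eight-membered β-keto lactone bridging C2 and C3. Re-forming C3–C2' turns this lactone into a cyclobutane.
- **Key disconnection:** retro-[2+2] across C2–C1' and C3–C2', back to the 2-methylpent-4-en-2-yl ester of 7-bromo-2-methyl-6-pivaloyloxychromone-3-carboxylic acid. A chiral Lewis acid chooses the face of C2.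
- **Chromone:** C-acylation of the tertiary acetoacetate with a 2-fluorobenzoyl chloride, then O1–C8a closure by fluoride displacement. Bromine is carried from the start, because late bromination of a 6-hydroxychromanone cannot be relied on to choose C7 over C5.
- **Ring order:** ring A is bought. Ring B forms in step 6, and the δ-lactone and cyclobutane form together in step 7. The cyclobutane is opened to the eight-membered lactone in step 8, and that lactone is excised in step 9.

Key step: step 7

Assumption: the sense of induction of the Sc(OTf)3–pybox complex on this new substrate cannot be predicted, so the (S,S)-ligand is written and its commercially available (R,R)-enantiomer is used instead if the C2 Re face proves to be the open one.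

## Route

Step 1
Reactants: 1 4-bromo-2-fluoro-5-methoxybenzoic acid
Product: 2 4-bromo-2-fluoro-5-hydroxybenzoic acid
Conditions: BBr3 (3 equiv), CH2Cl2, −78 °C to rt; H2O quench
Reagents that add atoms: none
Why: BBr3 demethylation of an aryl methyl ether, in which bromide attacks the methyl group of the boron-complexed ether while C–Br, C–F and the carboxyl group are untouched.

Step 2
Reactants: 2 4-bromo-2-fluoro-5-hydroxybenzoic acid
Product: 3 4-bromo-2-fluoro-5-(pivaloyloxy)benzoic acid
Conditions: PivCl (1.15 equiv), NaOH (2.3 equiv), THF/H2O, 0 °C; then HCl to pH 2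
Reagents that add atoms: pivaloyl chloride, CC(C)(C)C(=O)Cl
Why: Schotten–Baumann O-acylation, in which the phenoxide reacts faster than the carboxylate, any mixed anhydride is hydrolysed back in the aqueous base, and the bulky ester keeps ring A electron-poor for the SNAr and photochemical steps while resisting enolates and K2CO3.

Step 3
Reactants: 3 4-bromo-2-fluoro-5-(pivaloyloxy)benzoic acid
Product: 4 4-bromo-2-fluoro-5-(pivaloyloxy)benzoyl chloride
Conditions: SOCl2 (3 equiv), toluene, 75 °C; evaporation, used crude
Reagents that add atoms: thionyl chloride, O=S(Cl)Cl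
Why: Acid chloride formation through the acyl chlorosulfite, a reaction that aryl pivalates, aryl fluorides and aryl bromides tolerate.

Step 4
Reactants: 5 2-methylpent-4-en-2-ol; 6 2,2,6-trimethyl-4H-1,3-dioxin-4-one
Product: 8 2-methylpent-4-en-2-yl 3-oxobutanoate, via acetylketene 7 (not isolated)
Conditions: toluene, reflux, acetone distilled off
Reagents that add atoms: none
Why: Thermal retro-hetero-Diels–Alder cleavage of the dioxinone releases acetylketene 7, which acetoacetylates even a hindered tertiary alcohol under neutral conditions, and the homoallylic (not allylic) ester cannot undergo a Carroll rearrangement.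

Step 5
Reactants: 8 2-methylpent-4-en-2-yl 3-oxobutanoate; 4 4-bromo-2-fluoro-5-(pivaloyloxy)benzoyl chloride
Product: 9 2-methylpent-4-en-2-yl 2-[4-bromo-2-fluoro-5-(pivaloyloxy)benzoyl]-3-oxobutanoate (largely enolised)
Conditions: MgCl2 (1.1 equiv), pyridine (2.2 equiv), CH2Cl2, 0 °C to rt; then 1 M HCl
Reagents that add atoms: none
Why: Soft enolisation and C-acylation of a β-keto ester, in which the MgCl2-bound enolate has both oxygens tied to the metal and so reacts on carbon, while the weak base leaves the pivalate and the tertiary ester alone.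

Step 6
Reactants: 9 2-methylpent-4-en-2-yl 2-[4-bromo-2-fluoro-5-(pivaloyloxy)benzoyl]-3-oxobutanoate
Product: 10 2-methylpent-4-en-2-yl 7-bromo-2-methyl-4-oxo-6-(pivaloyloxy)-4H-chromene-3-carboxylate
Conditions: K2CO3 (1.5 equiv), dry DMF, 70 °C
Reagents that add atoms: none
Why: Intramolecular SNAr, in which the acetyl enolate oxygen displaces the fluoride ortho to the aroyl carbonyl and closes ring B as a 4-pyranone, fluoride leaving far faster than the para bromide and the anhydrous carbonate sparing both esters.

Step 7
Reactants: 10 2-methylpent-4-en-2-yl 7-bromo-2-methyl-4-oxo-6-(pivaloyloxy)-4H-chromene-3-carboxylate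
Product: 12 (2S,3S,2'S)-cyclobutane δ-lactone photoadduct: 7-bromo-2-methyl-6-(pivaloyloxy)chroman-4-one in which C2–C1'H2–C2'H–C3 is a cyclobutane and C3–C(=O)–O–CMe2–C3'H2–C2' is a δ-lactone; both fusions cis; ring B and lactone on opposite cyclobutane faces, via triplet 1,4-diradical 11 (not isolated)
Conditions: Sc(OTf)3 (10 mol%), (S,S)-t-Bu-pybox (12 mol%), 4 Å MS, CH2Cl2 (10 mM), Ar, −40 °C, 405 nm LED
Reagents that add atoms: none
Why: Proposed new method: the Sc(OTf)3–pybox cation should bind the C4 ketone and the C3 ester carbonyl as a chelate and shift the chromone absorption to the red, so that 405 nm light excites only the bound and facially shielded substrate, which crosses to its triplet (aided by the bromine) and behaves as a C2/C3 diradical. C3 then attacks the internal alkene carbon C2' in a 6-exo-trig closure that forms the δ-lactone and gives triplet 1,4-diradical 11 (tertiary, O1-stabilised radical at C2 and primary radical at C1'), and after spin inversion these two centres combine to form C2–C1' and close the cyclobutane. The closest known reaction types are the chiral-Lewis-acid-catalysed enantioselective intramolecular [2+2] photocycloadditions of cyclic enones and coumarins and the racemic [2+2] photocycloadditions of chromones, but a chromone-3-carboxylate reacting through its ester tether has not been shown. The ligand leaves the C2 Si/C3 Re face open and thereby sets C3 in the first bond, C2' follows because the short tether can only give a cis-fused lactone/cyclobutane pair, and C2 follows because the four-membered ring can only close cis on ring B, so one facial choice fixes all three centres as 2S,3S,2'S. The step needs straight (C2–C1', C3–C2') instead of crossed regiochemistry, which the four-atom tether secures because 6-exo closure is favoured over 7-endo, and it needs the minor E rotamer of the ester, which the gem-dimethyl group at C4' makes easier to reach. Low temperature and long-wavelength light should spare the C–Br bond, the acid-labile tertiary ester and the donor–acceptor C2–C3 bond of the product.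

Step 8
Reactants: 12 (2S,3S,2'S)-cyclobutane δ-lactone photoadduct
Product: 13 (2S)-eight-membered β-keto lactone: 7-bromo-2-methyl-6-(pivaloyloxy)chroman-4-one bridged C2–C1'H2–C2'H2–C3'H2–C4'Me2–O–C(=O)–C3 (C3 as epimer/enol mixture, of no consequence)
Conditions: SmI2 (2.5 equiv, 0.1 M in THF), t-BuOH (3 equiv), THF, −78 °C; then aq. NH4Cl
Reagents that add atoms: none
Why: SmI2-mediated reductive fragmentation of an α-keto cyclobutane (ketyl, then cyclobutylcarbinyl radical opening), in which trivalent samarium chelated between the C4 ketyl oxygen and the lactone carbonyl holds the lactone carbon in the ketyl plane and turns the exocyclic C3–C2' bond parallel to the ketyl p orbital while the endocyclic C3–C2 bond stays near the nodal plane, so strain-driven scission should give the chelated β-keto ester enolate and a C2' radical that is reduced and protonated to CH2, with HMPA-free SmI2 at −78 °C leaving the aryl bromide, the pivalate and C2 untouched.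

Step 9
Reactants: 13 (2S)-eight-membered β-keto lactone
Product: 16 (S)-7-bromo-2-(4-hydroxy-4-methylpentyl)-2-methyl-4-oxochroman-6-yl pivalate, via α-oxoketene 14 (not isolated), via β-keto acid 15 (not isolated)
Conditions: DMSO/H2O (20:1), Ar, 115 °C
Reagents that add atoms: none
Why: Neutral Krapcho-type dealkoxycarbonylation of a tert-alkyl β-keto ester, in which the enol expels the tertiary alcohol thermally to give α-oxoketene 14 (the pathway known for tert-butyl acetoacetates), water adds irreversibly to give β-keto acid 15 and CO2 is lost, so the C4'–O bond stays intact, no hydroxide has to attack a hindered and enolate-deactivated ester, and no base is present that could open ring B by retro-oxa-Michael reaction and racemise C2.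

Step 10
Reactants: 16 (S)-7-bromo-2-(4-hydroxy-4-methylpentyl)-2-methyl-4-oxochroman-6-yl pivalate
Product: 17 (S)-7-bromo-6-hydroxy-2-(4-hydroxy-4-methylpentyl)-2-methylchroman-4-one (target)
Conditions: K2CO3 (1.5 equiv), MeOH, 0 °C; then aq. NH4Cl
Reagents that add atoms: none
Why: Base-mediated methanolysis (transesterification) of an activated aryl ester, in which the C6 phenoxide formed is para to O1 and makes O1 a poor leaving group, so retro-oxa-Michael opening of ring B, the only path by which C2 could racemise, should not compete at 0 °C, and the ketone, tertiary alcohol and bromide are inert.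

## Compound list

1 | 4-bromo-2-fluoro-5-methoxybenzoic acid | COc1cc(C(=O)O)c(F)cc1Br | starting material
2 | 4-bromo-2-fluoro-5-hydroxybenzoic acid | Oc1cc(C(=O)O)c(F)cc1Br | intermediate
3 | 4-bromo-2-fluoro-5-(pivaloyloxy)benzoic acid | CC(C)(C)C(=O)Oc1cc(C(=O)O)c(F)cc1Br | intermediate
4 | 4-bromo-2-fluoro-5-(pivaloyloxy)benzoyl chloride | CC(C)(C)C(=O)Oc1cc(C(=O)Cl)c(F)cc1Br | intermediate
5 | 2-methylpent-4-en-2-ol | C=CCC(C)(C)O | starting material
6 | 2,2,6-trimethyl-4H-1,3-dioxin-4-one | CC1=CC(=O)OC(C)(C)O1 | starting material
7 | acetylketene | CC(=O)C=C=O | intermediate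
8 | 2-methylpent-4-en-2-yl 3-oxobutanoate | C=CCC(C)(C)OC(=O)CC(C)=O | intermediate
9 | 2-methylpent-4-en-2-yl 2-[4-bromo-2-fluoro-5-(pivaloyloxy)benzoyl]-3-oxobutanoate | C=CCC(C)(C)OC(=O)C(C(C)=O)C(=O)c1cc(OC(=O)C(C)(C)C)c(Br)cc1F | intermediate
10 | 2-methylpent-4-en-2-yl 7-bromo-2-methyl-4-oxo-6-(pivaloyloxy)-4H-chromene-3-carboxylate | C=CCC(C)(C)OC(=O)c1c(C)oc2cc(Br)c(OC(=O)C(C)(C)C)cc2c1=O | intermediate
11 | triplet 1,4-diradical (δ-lactone closed, radicals at C2 and C1') | O=C1OC(C)(C)C[C@@H]([CH2])[C@]12C(=O)c3cc(OC(=O)C(C)(C)C)c(Br)cc3O[C]2C | intermediate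
12 | (2S,3S,2'S)-cis,cis-fused cyclobutane δ-lactone photoadduct | O=C1OC(C)(C)C[C@H]2C[C@]3(C)Oc4cc(Br)c(OC(=O)C(C)(C)C)cc4C(=O)[C@]123 | intermediate
13 | (2S)-eight-membered β-keto lactone bridging C2 and C3 of the chromanone | CC1(C)CCC[C@]2(C)Oc3cc(Br)c(OC(=O)C(C)(C)C)cc3C(=O)C2C(=O)O1 | intermediate
14 | (S)-α-oxoketene (C3=C=O) with free tertiary alcohol | CC(C)(O)CCC[C@@]1(C)C(=C=O)C(=O)c2cc(OC(=O)C(C)(C)C)c(Br)cc2O1 | intermediate
15 | (2S)-7-bromo-2-(4-hydroxy-4-methylpentyl)-2-methyl-4-oxo-6-(pivaloyloxy)chromane-3-carboxylic acid | CC(C)(O)CCC[C@@]1(C)C(C(=O)O)C(=O)c2cc(OC(=O)C(C)(C)C)c(Br)cc2O1 | intermediate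
16 | (S)-7-bromo-2-(4-hydroxy-4-methylpentyl)-2-methyl-4-oxochroman-6-yl pivalate | CC(C)(O)CCC[C@@]1(C)CC(=O)c2cc(OC(=O)C(C)(C)C)c(Br)cc2O1 | intermediate
17 | (S)-7-bromo-6-hydroxy-2-(4-hydroxy-4-methylpentyl)-2-methylchroman-4-one | CC(C)(O)CCC[C@@]1(C)CC(=O)c2cc(O)c(Br)cc2O1 | target

## Step count and risks

Total step count: 10.
Longest linear sequence: 9 steps (steps 1, 2, 3, 5, 6, 7, 8, 9, 10).

**1. Step 7.**
- The triplet may decay before the ester has turned into its E rotamer and twisted over the ring.
- The diradical may revert by C3–C2' scission.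
- Facial selectivity may be poor if the substrate binds through C4=O alone.
- The Lewis acid may ionise the tertiary ester.

The fallback uses known chemistry: C2–C1' is made thermally and the enantiomers are separated. It sets out from 10 and returns at 16. Chromone 10 is treated with the organocopper reagent made from (4-methylpent-3-en-1-yl)magnesium bromide, CuBr·SMe2 and TMSCl in THF at −78 to −30 °C. This is conjugate addition to a chromone-3-carboxylate, and it should give racemic 2-methylpent-4-en-2-yl 7-bromo-2-methyl-2-(4-methylpent-3-en-1-yl)-4-oxo-6-(pivaloyloxy)chromane-3-carboxylate F1. Heating in wet DMSO as in step 9 removes the ester group together with its terminal alkene and gives racemic 7-bromo-2-methyl-2-(4-methylpent-3-en-1-yl)-4-oxochroman-6-yl pivalate F2. Mukaiyama hydration (Co(acac)2, PhSiH3, O2, THF) gives racemic 7-bromo-2-(4-hydroxy-4-methylpentyl)-2-methyl-4-oxochroman-6-yl pivalate F3. Preparative HPLC on a chiral stationary phase then delivers the (S)-enantiomer 16.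

**2. Step 8.** Bromide may be lost from the para-bromoaryl ketyl in competition with ring opening. The endocyclic C3–C2 bond may also break, toward the more stabilised tertiary α-oxy radical.

The fallback masks the halogen during the electron transfer. It answers the loss of bromide only; the choice between the two cyclobutane bonds still rests on the chelation control described in step 8. It sets out from 12 and returns at 16. Miyaura borylation of 12 (Pd(dppf)Cl2, B2pin2, KOAc, dioxane, 80 °C) gives the 7-(pinacolboryl) photoadduct F4. SmI2 cleavage as in step 8 gives the 7-(pinacolboryl) eight-membered β-keto lactone F5. Wet DMSO as in step 9 gives (S)-2-(4-hydroxy-4-methylpentyl)-2-methyl-4-oxo-7-(pinacolboryl)chroman-6-yl pivalate F6. Ipso-bromodeboronation with NaBr and chloramine-T (TsNClNa) in aqueous THF at rt restores the C7–Br bond and gives 16.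

**3. Step 9.** The alcohol may be released slowly from the medium-ring lactone, because the ketene is recaptured intramolecularly. Long heating may then erode the enantiomeric purity by reversible opening of ring B.

The fallback ionises the alkyl–oxygen bond instead of relying on acyl chemistry. It sets out from 13 and returns at 16. TFA in CH2Cl2 (0 °C to rt) ionises the tertiary C4'–O bond, and the liberated β-keto acid loses CO2 on gentle warming. This gives (S)-7-bromo-2-methyl-2-(4-methylpent-3-en-1-yl)-4-oxochroman-6-yl pivalate F7 together with its double-bond isomer (S)-7-bromo-2-methyl-2-(4-methylpent-4-en-1-yl)-4-oxochroman-6-yl pivalate F8. Both converge on 16 by Markovnikov Mukaiyama hydration (Co(acac)2, PhSiH3, O2, THF).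

Further compounds
F1 | step 7 | racemic 2-methylpent-4-en-2-yl 7-bromo-2-methyl-2-(4-methylpent-3-en-1-yl)-4-oxo-6-(pivaloyloxy)chromane-3-carboxylate | C=CCC(C)(C)OC(=O)C1C(=O)c2cc(OC(=O)C(C)(C)C)c(Br)cc2OC1(C)CCC=C(C)C
F2 | step 7 | racemic 7-bromo-2-methyl-2-(4-methylpent-3-en-1-yl)-4-oxochroman-6-yl pivalate | CC(C)=CCCC1(C)CC(=O)c2cc(OC(=O)C(C)(C)C)c(Br)cc2O1
F3 | step 7 | racemic 7-bromo-2-(4-hydroxy-4-methylpentyl)-2-methyl-4-oxochroman-6-yl pivalate | CC(C)(O)CCCC1(C)CC(=O)c2cc(OC(=O)C(C)(C)C)c(Br)cc2O1
F4 | step 8 | 7-(pinacolboryl) photoadduct | O=C1OC(C)(C)C[C@H]2C[C@]3(C)Oc4cc(B5OC(C)(C)C(C)(C)O5)c(OC(=O)C(C)(C)C)cc4C(=O)[C@]123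
F5 | step 8 | 7-(pinacolboryl) eight-membered β-keto lactone | CC1(C)CCC[C@]2(C)Oc3cc(B4OC(C)(C)C(C)(C)O4)c(OC(=O)C(C)(C)C)cc3C(=O)C2C(=O)O1
F6 | step 8 | (S)-2-(4-hydroxy-4-methylpentyl)-2-methyl-4-oxo-7-(pinacolboryl)chroman-6-yl pivalate | CC(C)(O)CCC[C@@]1(C)CC(=O)c2cc(OC(=O)C(C)(C)C)c(B3OC(C)(C)C(C)(C)O3)cc2O1
F7 | step 9 | (S)-7-bromo-2-methyl-2-(4-methylpent-3-en-1-yl)-4-oxochroman-6-yl pivalate | CC(C)=CCC[C@@]1(C)CC(=O)c2cc(OC(=O)C(C)(C)C)c(Br)cc2O1
F8 | step 9 | (S)-7-bromo-2-methyl-2-(4-methylpent-4-en-1-yl)-4-oxochroman-6-yl pivalate | C=C(C)CCC[C@@]1(C)CC(=O)c2cc(OC(=O)C(C)(C)C)c(Br)cc2O1
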